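The readings are calculated with constants of no real substance, noise included.

Target read point by point misleads: it falls from 4.9% to 1.0% in the north-west run, yet climbs from 2.4% to 4.0% in the west run, and each reading scatters by 1 percentage point.

the same everywhere: starting material 0.10 M; impurity 46 µM
- north-east: other conformer 0.50 equiv; free catalyst 0.05 mol%; run made earlier
- north-west: other conformer 0.50 equiv; free catalyst 0.2 mol%; run made earlier
- west: other conformer 1 equiv; free catalyst 0.1 mol%; run made earlier
- flask: other conformer 0.500 equiv; free catalyst 0.1 mol%; time 12 h

| run | time / h | target / % | isomer of the product / % | starting material / % |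
|---|---|---|---|---|
| north-east | 4.00 | 0 | 34.4 | 52.4 |
| north-east | 8.00 | 4.0 | 52.5 | 39.4 |
| north-east | 10.0 | 1.3 | 60.2 | 34.1 |
| north-east | 15.0 | 1.9 | 72.8 | 22.2 |
| north-west | 1.00 | 4.0 | 80.3 | 13.8 |
| north-west | 2.50 | 4.9 | 95.9 | 1.4 |
| north-west | 6.00 | 3.1 | 96.4 | 0 |
| north-west | 15.0 | 1.0 | 96.6 | 0.3 |
| west | 4.00 | 2.4 | 93.9 | 2.1 |
| west | 8.00 | 3.0 | 95.8 | 0.7 |
| west | 10.0 | 3.9 | 95.7 | 0.4 |
| west | 15.0 | 4.0 | 97.3 | 0 |

(readings scatter by 1 percentage point)

- a reading or a percentage of target counts all its forms, free or not

1. share of target in target plus isomer of the product at 20 s
2. share of target in target plus isomer of the product at 12 h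

So sum first and divide afterwards. Target summed over target plus isomer of the product gives 3.17% in the north-east run, 3.40% in the north-west run and 3.36% in the west run. All the readings together give 3.33%: the pooled share, a selectivity, meaning all target readings summed over all target and isomer readings summed.

Yet the pace differs widely: starting material reads 52.4% after 4.00 h in the north-east run and 13.8% after 1.00 h in the north-west run. By time, the first readings of the runs pool to 2.98% and the last to 2.52%, a difference of 0.46 points between sums of readings that each scatter by 1 point. The reckoning here therefore takes 3.33% for this flask at both times, though no reading stands earlier than 1.00 h.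

The forecast gives 5% at 20 s, higher than that reckoning and called “perhaps about 5%, and uncertain”, and 3.2% at 12 h.

The flask gives 3.03% at 20 s and 3.03% at 12 h.

    starting material ⇌ other conformer, settled at all times (K = 0.160)
    starting material + free catalyst → free catalyst + target (k = 0.230 M⁻¹ s⁻¹)
    free catalyst + other conformer → free catalyst + isomer of the product (k = 46.0 M⁻¹ s⁻¹)
    2 free catalyst ⇌ resting dimer, settled at all times (K = 5500 M⁻¹)
    free catalyst + impurity → spent catalyst (k = 160 M⁻¹ s⁻¹)
    free catalyst + target ⇌ idle complex, settled at all times (K = 28.0 M⁻¹)

The rate constant into target, divided by itself plus the conformer equilibrium constant times the rate constant into the isomer of the product, is 3.03%. The neighbour flask with 0.040 M of starting material holds 79.3% of its charge as starting material at 12 h, with free catalyst at 0% of the catalyst charged, and its share stands at 3.03%. The pooled share, a reading with its scatter, puts target at 3.33% in this flask, which holds 3.03%, and at 0.266% in the neighbour flask, which holds 0.242%.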